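## Analysis of the target

The target 20 (C24H14O11) is a flat, fully aromatic polyether with no stereocentre. Ring E (3,5-dihydroxyphenyl) is joined by an ether oxygen to ring D, ring D is fused through a 1,4-dioxin ring to the central ring C, and ring C is fused through a furan ring to ring A. The carbons are labelled as follows:

- Ring C: C1 (dioxin O), C2 (OH), C3 (H), C4 (furan O), C5 (furan C), C6 (dioxin O).
- Ring D: D1 (O–ring E), D2 (OH), D3 (H), D4 (OH), D5 and D6 (dioxin O), with the bridges D6–O–C1 and D5–O–C6.
- Ring A: A1 (furan O), A2 (H), A3 (OH), A4 (H), A5 (OH), A6 (bonded to C5).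

The seven phenolic hydroxyls sit on very electron-rich rings and are oxidised easily, above all in base, so they must be carried as alkyl ethers and freed last. The synthesis is hard for three reasons:

- Ring D carries five oxygens, and ring C carries four oxygens and one carbon substituent, each in a fixed order.
- The unsymmetrical dioxin must be closed in one orientation (D6 to C1, D5 to C6).
- The two positions ortho to the C4 oxygen (C3 and C5) must be told apart.

The strategy rests on ring A. It shares the A1–A6 bond with the furan, and its six carbons fall into three two-carbon units: A1–A2 on the furan oxygen, A6–A5 on C5, and a free unit A3–A4. The oxygens at A3 and A5 are meta to each other, which is the pattern that three alkynes give when two of them are alkynyl ethers.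

## Retrosynthetic reasoning

**20 to 19.** The seven O–alkyl bonds (five methyl, two ethyl) are cut last. The free polyphenol would not survive bases, organolithiums or copper and palladium catalysts, so every hydroxyl travels as an ether. One Lewis-acid dealkylation must cleave all alkyl–oxygen bonds and leave the diaryl ether, dioxin and furan C–O bonds, which have no sp3 carbon.

**19 to 18 and 14.** Three C–C bonds of ring A are cut: A1–A6 (the furan C–C bond), A2–A3 and A4–A5. This leaves diyne 18, which carries an ethynyloxy group on C4 and an ethoxyethynyl group on C5, and ethoxyacetylene 14. The cut is made here because it removes the furan and ring A together and reduces ring A to two-carbon units. The forward reaction must join the two tethered alkynes first and then take up 14 in one orientation, at a temperature the alkynyl ethers tolerate.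

**18 to 11, 12 and 14.** The terminal alkynyl ether of 18 comes from the dichlorovinyl ether 15 by elimination. The aryl–alkyne bond at C5 comes from the aryl iodide 13 and 14 by cross-coupling. The O–vinyl bond comes from the ortho-iodophenol 11 and trichloroethylene 12. The order is forced. The phenol is etherified first, because a free ortho-alkynylphenol would cyclise to a benzofuran. The iodide is coupled before the organolithium step, because it would otherwise undergo halogen–lithium exchange.

**11 to 8.** The C5–I bond and then the C4–O bond are cut, giving the dibenzodioxin 8, whose ring C carries only the C2 methoxy group. C4 is the only aromatic C–H in 8 without an ortho substituent, so a sterically governed C–H borylation and oxidation can place the hydroxyl there (phenol 10). This saves carrying a protected hydroxyl through the dioxin assembly. Iodination of 10 must then choose C5 over C3. C5 is para to the C2 methoxy group and flanked only by the tied-back dioxin oxygen, whereas C3 is screened by the in-plane methyl of that methoxy group.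

**8 to 5.** The dioxin is opened at the D6–O–C1 bond, giving phenol 7 with a bromide on C1. This tetra-ortho-substituted ether is better closed intramolecularly. The D6 hydroxyl of 7 is traced to the formyl group of aldehyde 5 through a peracid oxidation. The formyl group is therefore a latent oxygen.

**5 to 1, 2 and 4.** The two remaining aryl ether bonds on ring D (D5–O–C6 and D1–O–ring E) are cut next to the formyl group. Both are made by nucleophilic aromatic substitution of the two ortho fluorides of the symmetric aldehyde 1, first with the bromophenol 2 (giving 3), then with 3,5-dimethoxyphenol 4. Cutting here gives every oxygen of ring D a defined origin: D2 and D4 from the methoxy groups of 1, D1 and D5 from its fluorides, D6 from its formyl carbon. Each dioxin C–O bond is formed in its own step, so the orientation of the dioxin is not left to chance. The hindered phenol 2 is used first, on the more reactive difluoride.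

## Alternatives that were turned down

**Alternative 1: benzannulation that builds ring C.** Ring C is cut at four C–C bonds. Two of its carbons come from the furan of a benzofuran, two from the diazo ketone side chain of A1, and two from the alkyne A2 (di-tert-butoxyethyne). In the forward step A1 is irradiated with A2 and then warmed. A Wolff shift, a (2+2) cycloaddition, a 4π ring opening and a 6π closure onto benzofuran C3 give the dibenzofuranol A3.
- For it: the most substituted ring is made in one pericyclic cascade, with no aromatic substitution on ring C. On this point it is stronger than the chosen route, which relies on a site-selective borylation and iodination of ring C.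
- Against it: A3 carries two identical tert-butoxy groups on the carbons that must become C1 (dioxin oxygen) and C2 (free hydroxyl), and they cannot be told apart. A2 is a labile alkyne that needs its own synthesis. The whole dioxin, with the pentaoxygenated ring D and ring E, would still have to be attached to an oxidation-prone dibenzofuranol, by two hindered aryl ether bonds and with no activating group left.
- Comparison: the chosen route assembles the robust permethylated dioxin first and adds the simple rings last. Alternative 1 makes the hard ring early but leaves the orientation of the dioxin for the end, and needs clearly more steps after its key step.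

**Alternative 2: ring A by Claisen condensation.** Ring A is cut at the A3–A4 bond. The precursor A4 is the dibenzodioxin-fused benzofuran with an acetyl group on furan C3 and a methyl acetate arm on furan C2. In the forward step an alkoxide base forms the methyl ketone enolate, which attacks the ester. The cyclic 1,3-diketone aromatises to A5, the penta-O-methyl ether with both ring A hydroxyls free.
- For it: the key step is a simple base-mediated condensation with no metal and no orientation question, and it frees two hydroxyls directly. In that step it is at least as safe as the chosen one.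
- Against it: A4 needs an acyl group placed at C5 of ring C (the same C5 versus C3 problem), then a furan construction with the acetate arm, which is several steps where the chosen route needs one. The CH2 between ester and furan is the most acidic site, and its enolate cannot close a six-membered ring, so it only lowers the concentration of the productive enolate. The free resorcinol of A5 is formed in base, where it is air-sensitive.
- Comparison: the chosen strategy forms the furan and ring A together from the ortho-iodophenol and is shorter.

**Alternative 3: furan closed by C–H arylation.** Only the furan C–C bond (C5–A6) is cut. The precursor A6 carries a bromine on C5 and a 3,5-dimethoxyphenyl ether on C4. In the forward step a palladium–trialkylphosphine catalyst with carbonate base arylates an ortho C–H of that ether, giving the hepta-O-methyl ether A7.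
- For it: this ring closure is well established for dibenzofurans, the aryl ether is symmetric so there is no orientation question, and all protecting groups are methyl. From the ortho-halophenol it is two steps shorter than the chosen sequence. On precedent and step count it is the stronger option.
- Against it: it needs a hindered diaryl ether made next to the halogen, and a C–H bond flanked by two oxygens must be metalated at high temperature.
- Comparison: the chosen strategy builds ring A from two-carbon units at room temperature and closes two rings and three C–C bonds in one catalytic step. It also lets the ring A substituents be varied through the alkyne. Because the two routes share the ortho-halophenol, alternative 3 is kept as the fallback for the key step.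

Key step: step 10

Assumption: 2,6-difluoro-3,5-dimethoxybenzaldehyde (1) is taken as a purchasable building block; it is the aldehyde of the catalogue alcohol (2,6-difluoro-3,5-dimethoxyphenyl)methanol and would otherwise be made from it by one MnO2 oxidation.

## Route

**Step 1**
Reactants: 1 2,6-difluoro-3,5-dimethoxybenzaldehyde; 2 2-bromo-3-methoxyphenol
Product: 3 2-(2-bromo-3-methoxyphenoxy)-6-fluoro-3,5-dimethoxybenzaldehyde
Conditions: K2CO3, DMF, 80 °C (1 in slight excess)
Reagents that add atoms: none
Why: Nucleophilic aromatic substitution (SNAr); both fluorides of the symmetric aldehyde 1 are ortho to the formyl group, which stabilises the Meisenheimer adduct. The aryloxy group that enters and the bulk of the ortho-bromophenoxide slow a second substitution, so the mono-ether should prevail.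

**Step 2**
Reactants: 3 2-(2-bromo-3-methoxyphenoxy)-6-fluoro-3,5-dimethoxybenzaldehyde; 4 3,5-dimethoxyphenol
Product: 5 2-(2-bromo-3-methoxyphenoxy)-6-(3,5-dimethoxyphenoxy)-3,5-dimethoxybenzaldehyde
Conditions: Cs2CO3, DMSO, 110 °C
Reagents that add atoms: none
Why: Second SNAr at the remaining ortho fluoride by the unhindered phenoxide of 4; the ring is less activated now, hence the more forcing conditions. The aryl bromide is inert to carbonate.

**Step 3**
Reactants: 5 2-(2-bromo-3-methoxyphenoxy)-6-(3,5-dimethoxyphenoxy)-3,5-dimethoxybenzaldehyde
Product: 7 2-(2-bromo-3-methoxyphenoxy)-6-(3,5-dimethoxyphenoxy)-3,5-dimethoxyphenol, via aryl formate 6 (not isolated)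
Conditions: mCPBA, CH2Cl2, 0 °C to rt; then MeOH, K2CO3 (cat.), rt, under argon
Reagents that add atoms: 3-chloroperbenzoic acid (mCPBA), OOC(=O)c1cccc(Cl)c1
Why: Baeyer–Villiger (Dakin-type) oxidation; the aryl group with two ortho oxygen donors migrates in the Criegee adduct in preference to hydride, and the aryl formate is methanolysed. The formyl group thus serves first as SNAr activator and then as the latent D6 hydroxyl.

**Step 4**
Reactants: 7 2-(2-bromo-3-methoxyphenoxy)-6-(3,5-dimethoxyphenoxy)-3,5-dimethoxyphenol
Product: 8 4-(3,5-dimethoxyphenoxy)-1,3,6-trimethoxydibenzo[b,e][1,4]dioxine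
Conditions: CuI (cat.), N,N-dimethylglycine (cat.), Cs2CO3, 1,4-dioxane, 100 °C, degassed
Reagents that add atoms: none
Why: Intramolecular Ullmann ether synthesis; the copper phenoxide at D6 substitutes the only aryl bromide (C1), which sits ortho to the existing ether bridge, and closes the six-membered dioxin ring. Because each dioxin C–O bond is made in a separate step, the orientation D6–O–C1 and D5–O–C6 is fixed.

**Step 5**
Reactants: 8 4-(3,5-dimethoxyphenoxy)-1,3,6-trimethoxydibenzo[b,e][1,4]dioxine
Product: 10 6-(3,5-dimethoxyphenoxy)-4,7,9-trimethoxydibenzo[b,e][1,4]dioxin-2-ol, via pinacol boronate 9 (not isolated)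
Conditions: [Ir(OMe)(cod)]2 (cat.), 4,4'-di-tert-butyl-2,2'-bipyridine (cat.), B2pin2, THF, 80 °C; then aq. H2O2, NaOH, 0 °C
Reagents that add atoms: bis(pinacolato)diboron, CC1(C)OB(OC1(C)C)B1OC(C)(C)C(C)(C)O1 (boryl group of 9); hydrogen peroxide, OO (oxygen of the new hydroxyl)
Why: Iridium-catalysed C–H borylation followed by oxidation in the same flask; the borylation is governed by sterics and should take C4 of ring C, the only aromatic C–H of 8 with no ortho substituent (every other C–H is flanked by at least one oxygen substituent).

**Step 6**
Reactants: 10 6-(3,5-dimethoxyphenoxy)-4,7,9-trimethoxydibenzo[b,e][1,4]dioxin-2-ol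
Product: 11 6-(3,5-dimethoxyphenoxy)-1-iodo-4,7,9-trimethoxydibenzo[b,e][1,4]dioxin-2-ol
Conditions: I2 (1.0 equiv), NaHCO3, THF–H2O, 0 °C
Reagents that add atoms: iodine, II
Why: Electrophilic ortho-iodination of a phenoxide; C5 is para to the C2 methoxy group and flanked only by the tied-back dioxin oxygen, whereas C3 is screened by the in-plane methyl of that methoxy group, so iodine should enter at C5. The neutral aryl ether rings react far more slowly than the phenoxide with this mild electrophile.

**Step 7**
Reactants: 11 6-(3,5-dimethoxyphenoxy)-1-iodo-4,7,9-trimethoxydibenzo[b,e][1,4]dioxin-2-ol; 12 trichloroethylene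
Product: 13 2-[(E)-1,2-dichloroethenyl]oxy-6-(3,5-dimethoxyphenoxy)-1-iodo-4,7,9-trimethoxydibenzo[b,e][1,4]dioxine
Conditions: K2CO3, DMF, 70 °C
Reagents that add atoms: none
Why: Base eliminates HCl from trichloroethylene to dichloroacetylene, to which the phenoxide adds anti, giving the (E)-1,2-dichlorovinyl ether (the established entry to aryl alkynyl ethers). Etherification also prevents benzofuran formation in the next step.

**Step 8**
Reactants: 13 2-[(E)-1,2-dichloroethenyl]oxy-6-(3,5-dimethoxyphenoxy)-1-iodo-4,7,9-trimethoxydibenzo[b,e][1,4]dioxine; 14 ethoxyacetylene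
Product: 15 2-[(E)-1,2-dichloroethenyl]oxy-6-(3,5-dimethoxyphenoxy)-1-(ethoxyethynyl)-4,7,9-trimethoxydibenzo[b,e][1,4]dioxine
Conditions: PdCl2(PPh3)2 (cat.), CuI (cat.), Et3N, THF, rt; 14 as its hexane solution, in excess
Reagents that add atoms: none
Why: Sonogashira coupling of the aryl iodide with the terminal alkynyl ether at room temperature, where the vinyl chlorides do not undergo oxidative addition. The iodide is consumed here, before any organolithium is used.

**Step 9**
Reactants: 15 2-[(E)-1,2-dichloroethenyl]oxy-6-(3,5-dimethoxyphenoxy)-1-(ethoxyethynyl)-4,7,9-trimethoxydibenzo[b,e][1,4]dioxine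
Product: 18 6-(3,5-dimethoxyphenoxy)-1-(ethoxyethynyl)-2-(ethynyloxy)-4,7,9-trimethoxydibenzo[b,e][1,4]dioxine, via chloroethynyl ether 16 (not isolated), via lithium acetylide 17 (not isolated)
Conditions: n-BuLi (excess), THF, −78 to −40 °C; then H2O, −78 °C; product kept cold and used at once
Reagents that add atoms: none
Why: n-BuLi eliminates HCl from the dichlorovinyl ether to the chloroalkynyl ether and then exchanges chlorine for lithium; protonation of the lithium acetylide gives the terminal aryl ethynyl ether. At −78 °C the internal ethoxyalkyne should not be attacked.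

**Step 10**
Reactants: 18 6-(3,5-dimethoxyphenoxy)-1-(ethoxyethynyl)-2-(ethynyloxy)-4,7,9-trimethoxydibenzo[b,e][1,4]dioxine; 14 ethoxyacetylene
Product: 19 penta-O-methyl di-O-ethyl ether of the target (ethoxy groups at A3 and A5 of ring A)
Conditions: [Rh(cod)2]BF4 (cat.), BINAP (cat.), catalyst pre-activated with H2; 14 (excess), CH2Cl2, rt, slow addition of 18
Reagents that add atoms: none
Why: Cationic monovalent rhodium with BINAP binds the two tethered alkynes of 18 and couples them oxidatively to a rhodacyclopentadiene, forming the furan C–C bond (A1–A6); 14 then inserts into a Rh–C bond, and reductive elimination from trivalent rhodium forms the last C–C bond and releases ring A. The closest known reaction type is the cationic rhodium-catalysed (2+2+2) cycloaddition of oxygen-tethered aryl diynes with monoalkynes to dibenzofurans. The furan closes in the oxidative coupling as a five-membered ring, because the three-atom tether (ether oxygen, C4, C5) holds both alkynes on the metal; ring A closes in the reductive elimination as a six-membered ring made of three two-carbon units. No stereocentre is formed. The step needs cross- over homo-trimerisation, which the fast intramolecular diyne coupling and slow addition of 18 to excess 14 should secure. It also needs one orientation of 14, with its oxygen-bearing carbon bonded to the unsubstituted diyne terminus (A2); the ethoxy group on the other rhodacycle terminus should enforce this sterically, so that the two ethoxy groups end meta to each other and to the furan oxygen. Room temperature keeps the alkynyl ethers from rearranging to ketenes.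

**Step 11**
Reactants: 19 penta-O-methyl di-O-ethyl ether of the target
Product: 20 target
Conditions: BBr3 (excess), CH2Cl2, −78 °C to rt; then H2O; work-up under argon
Reagents that add atoms: none
Why: Lewis-acid ether cleavage; BBr3 coordinates each alkyl aryl ether and bromide attacks the methyl or ethyl carbon. The diaryl ether, dioxin and furan C–O bonds offer no sp3 carbon and remain.

## Compound list

1 | 2,6-difluoro-3,5-dimethoxybenzaldehyde | O=Cc1c(F)c(OC)cc(OC)c1F | starting material
2 | 2-bromo-3-methoxyphenol | COc1cccc(O)c1Br | starting material
3 | 2-(2-bromo-3-methoxyphenoxy)-6-fluoro-3,5-dimethoxybenzaldehyde | O=Cc1c(F)c(OC)cc(OC)c1Oc1cccc(OC)c1Br | intermediate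
4 | 3,5-dimethoxyphenol | COc1cc(O)cc(OC)c1 | starting material
5 | 2-(2-bromo-3-methoxyphenoxy)-6-(3,5-dimethoxyphenoxy)-3,5-dimethoxybenzaldehyde | O=Cc1c(Oc2cc(OC)cc(OC)c2)c(OC)cc(OC)c1Oc1cccc(OC)c1Br | intermediate
6 | 2-(2-bromo-3-methoxyphenoxy)-6-(3,5-dimethoxyphenoxy)-3,5-dimethoxyphenyl formate | O=COc1c(Oc2cc(OC)cc(OC)c2)c(OC)cc(OC)c1Oc1cccc(OC)c1Br | intermediate
7 | 2-(2-bromo-3-methoxyphenoxy)-6-(3,5-dimethoxyphenoxy)-3,5-dimethoxyphenol | Oc1c(Oc2cc(OC)cc(OC)c2)c(OC)cc(OC)c1Oc1cccc(OC)c1Br | intermediate
8 | 4-(3,5-dimethoxyphenoxy)-1,3,6-trimethoxydibenzo[b,e][1,4]dioxine | COc1cc(OC)cc(Oc2c(OC)cc(OC)c3c2Oc2c(OC)cccc2O3)c1 | intermediate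
9 | 2-[6-(3,5-dimethoxyphenoxy)-4,7,9-trimethoxydibenzo[b,e][1,4]dioxin-2-yl]-4,4,5,5-tetramethyl-1,3,2-dioxaborolane | COc1cc(OC)cc(Oc2c(OC)cc(OC)c3c2Oc2c(OC)cc(B4OC(C)(C)C(C)(C)O4)cc2O3)c1 | intermediate
10 | 6-(3,5-dimethoxyphenoxy)-4,7,9-trimethoxydibenzo[b,e][1,4]dioxin-2-ol | COc1cc(OC)cc(Oc2c(OC)cc(OC)c3c2Oc2c(OC)cc(O)cc2O3)c1 | intermediate
11 | 6-(3,5-dimethoxyphenoxy)-1-iodo-4,7,9-trimethoxydibenzo[b,e][1,4]dioxin-2-ol | COc1cc(OC)cc(Oc2c(OC)cc(OC)c3c2Oc2c(OC)cc(O)c(I)c2O3)c1 | intermediate
12 | trichloroethylene | ClC=C(Cl)Cl | starting material
13 | 2-[(E)-1,2-dichloroethenyl]oxy-6-(3,5-dimethoxyphenoxy)-1-iodo-4,7,9-trimethoxydibenzo[b,e][1,4]dioxine | COc1cc(OC)cc(Oc2c(OC)cc(OC)c3c2Oc2c(OC)cc(O/C(Cl)=C\Cl)c(I)c2O3)c1 | intermediate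
14 | ethoxyacetylene | CCOC#C | starting material
15 | 2-[(E)-1,2-dichloroethenyl]oxy-6-(3,5-dimethoxyphenoxy)-1-(ethoxyethynyl)-4,7,9-trimethoxydibenzo[b,e][1,4]dioxine | COc1cc(OC)cc(Oc2c(OC)cc(OC)c3c2Oc2c(OC)cc(O/C(Cl)=C\Cl)c(C#COCC)c2O3)c1 | intermediate
16 | 2-(chloroethynyloxy)-6-(3,5-dimethoxyphenoxy)-1-(ethoxyethynyl)-4,7,9-trimethoxydibenzo[b,e][1,4]dioxine | COc1cc(OC)cc(Oc2c(OC)cc(OC)c3c2Oc2c(OC)cc(OC#CCl)c(C#COCC)c2O3)c1 | intermediate
17 | lithium acetylide of 18 (lithium on the terminal carbon of the ethynyloxy group) | COc1cc(OC)cc(Oc2c(OC)cc(OC)c3c2Oc2c(OC)cc(OC#C[Li])c(C#COCC)c2O3)c1 | intermediate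
18 | 6-(3,5-dimethoxyphenoxy)-1-(ethoxyethynyl)-2-(ethynyloxy)-4,7,9-trimethoxydibenzo[b,e][1,4]dioxine | COc1cc(OC)cc(Oc2c(OC)cc(OC)c3c2Oc2c(OC)cc(OC#C)c(C#COCC)c2O3)c1 | intermediate
19 | penta-O-methyl di-O-ethyl ether of the target (ethoxy at A3 and A5; methoxy on rings C, D and E) | COc1cc(OC)cc(Oc2c(OC)cc(OC)c3c2Oc2c(OC)cc4oc5cc(OCC)cc(OCC)c5c4c2O3)c1 | intermediate
20 | target: benzofuro-fused dibenzo[1,4]dioxin heptaol carrying a 3,5-dihydroxyphenoxy group on D1 | Oc1cc(O)cc(Oc2c(O)cc(O)c3c2Oc2c(O)cc4oc5cc(O)cc(O)c5c4c2O3)c1 | target

## Step count and least certain steps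

Total: 11 steps. Longest linear sequence: 11 steps (1 or 2 to 20).

**Step 10 (key step).** Three electron-rich alkynyl ethers meet one cationic metal. Homo-trimerisation of 14 or oligomerisation of 18 may outrun the cross reaction. Insertion of 14 in the reverse orientation would give the ortho-diethoxy isomer. The Lewis-acidic catalyst may also hydrate the alkynyl ethers or turn them into ketenes. The fallback leaves the cycloaddition and closes only the furan, with ring A bought. It sets out from 11. Chan–Lam coupling with (3,5-dimethoxyphenyl)boronic acid (Cu(OAc)2, pyridine, air, CH2Cl2, rt) should give the iodo diaryl ether F1. Palladium-catalysed C–H arylation (Pd(OAc)2, PCy3·HBF4, K2CO3, DMA, 130 °C) then closes the furan to the hepta-O-methyl ether F2, which is the same compound as A7. BBr3 converts F2 into 20, where the fallback rejoins the route.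

**Step 6.** The two positions ortho to the phenol may not be discriminated well enough, a second iodine may enter, and ring E may be iodinated if the phenoxide is not fully formed. The fallback replaces electrophilic substitution by directed ortho-metalation with a silicon block. It sets out from 10. Diethylcarbamoyl chloride and NaH give the carbamate F3. s-BuLi/TMEDA at −78 °C then TMSCl should silylate the site between the carbamate and the methoxy group (C3), giving the silane F4. A second lithiation can then only occur at C5, and quenching with I2 gives the iodide F5. TFA removes the silyl group to give the iodo carbamate F6, and NaOH in ethanol frees the phenol 11, where the route is rejoined.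

**Step 4.** Substitution at the hindered, electron-rich bromide may be slow, so that protodebromination and oxidative decay of the electron-rich phenoxide at 100 °C take over. The fallback changes the polarity of the carbon partner. It sets out from 7. Miyaura borylation of the bromide (PdCl2(dppf), B2pin2, KOAc, dioxane, 90 °C) gives the boronate phenol F7. Intramolecular Chan–Lam etherification (Cu(OAc)2, pyridine, O2, CH2Cl2, rt) closes the dioxin at room temperature and returns to 8.

**Step 2.** The second fluoride is more hindered and less activated. Substitution may be slow, the aryloxy group already in place may be exchanged by the incoming phenoxide, and the aldehyde may degrade in hot base. The fallback introduces the oxygen first and the aryl group second. It sets out from 3. KOH in DMSO–H2O replaces the fluoride by the small hydroxide, giving the salicylaldehyde F8. Chan–Lam arylation with (3,5-dimethoxyphenyl)boronic acid (Cu(OAc)2, pyridine, air) then gives 5, where the route is rejoined.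

**Step 8.** Oxidative addition at the iodide flanked by two oxygens may be slow at room temperature, while copper promotes homocoupling or hydration of the volatile alkyne 14. The fallback uses a preformed organometallic instead of the copper acetylide. It sets out from 13 and 14. Deprotonation of 14 with n-BuLi and addition of ZnCl2 gives (ethoxyethynyl)zinc chloride F9. Negishi coupling with 13 (Pd(PPh3)4, THF, rt) gives 15, where the route is rejoined.

## Further compounds

F1 | step 10 | 3,5-dimethoxyphenyl ether of 11 (aryloxy on C4, iodine on C5) | COc1cc(OC)cc(Oc2c(OC)cc(OC)c3c2Oc2c(OC)cc(Oc4cc(OC)cc(OC)c4)c(I)c2O3)c1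
F2 | step 10 | hepta-O-methyl ether of 20 | COc1cc(OC)cc(Oc2c(OC)cc(OC)c3c2Oc2c(OC)cc4oc5cc(OC)cc(OC)c5c4c2O3)c1
F3 | step 6 | N,N-diethylcarbamate of 10 | COc1cc(OC)cc(Oc2c(OC)cc(OC)c3c2Oc2c(OC)cc(OC(=O)N(CC)CC)cc2O3)c1
F4 | step 6 | N,N-diethylcarbamate of 10 with a trimethylsilyl group on C3 | COc1cc(OC)cc(Oc2c(OC)cc(OC)c3c2Oc2c(OC)c([Si](C)(C)C)c(OC(=O)N(CC)CC)cc2O3)c1
F5 | step 6 | N,N-diethylcarbamate of 10 with trimethylsilyl on C3 and iodine on C5 | COc1cc(OC)cc(Oc2c(OC)cc(OC)c3c2Oc2c(OC)c([Si](C)(C)C)c(OC(=O)N(CC)CC)c(I)c2O3)c1
F6 | step 6 | N,N-diethylcarbamate of 11 | COc1cc(OC)cc(Oc2c(OC)cc(OC)c3c2Oc2c(OC)cc(OC(=O)N(CC)CC)c(I)c2O3)c1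
F7 | step 4 | 2-(3,5-dimethoxyphenoxy)-3,5-dimethoxy-6-[3-methoxy-2-(4,4,5,5-tetramethyl-1,3,2-dioxaborolan-2-yl)phenoxy]phenol | Oc1c(Oc2cc(OC)cc(OC)c2)c(OC)cc(OC)c1Oc1cccc(OC)c1B1OC(C)(C)C(C)(C)O1
F8 | step 2 | 2-(2-bromo-3-methoxyphenoxy)-6-hydroxy-3,5-dimethoxybenzaldehyde | O=Cc1c(O)c(OC)cc(OC)c1Oc1cccc(OC)c1Br
F9 | step 8 | (ethoxyethynyl)zinc chloride | CCOC#C[Zn]Cl
A1 | alternative 1 | 2-diazo-1-(4,6-dimethoxy-1-benzofuran-2-yl)ethan-1-one | COc1cc(OC)c2cc(C(=O)C=[N+]=[N-])oc2c1
A2 | alternative 1 | di-tert-butoxyethyne | CC(C)(C)OC#COC(C)(C)C
A3 | alternative 1 | 2,3-di-tert-butoxy-7,9-dimethoxydibenzofuran-1-ol | COc1cc(OC)c2c(c1)oc1cc(OC(C)(C)C)c(OC(C)(C)C)c(O)c12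
A4 | alternative 2 | penta-O-methyl dibenzodioxin-fused benzofuran with acetyl on furan C3 and a methyl acetate arm on furan C2 | COc1cc(OC)cc(Oc2c(OC)cc(OC)c3c2Oc2c(OC)cc4oc(CC(=O)OC)c(C(C)=O)c4c2O3)c1
A5 | alternative 2 | penta-O-methyl ether of 20 with both ring A hydroxyls free | COc1cc(OC)cc(Oc2c(OC)cc(OC)c3c2Oc2c(OC)cc4oc5cc(O)cc(O)c5c4c2O3)c1
A6 | alternative 3 | dibenzodioxin with bromine on C5 and a 3,5-dimethoxyphenoxy group on C4 | COc1cc(OC)cc(Oc2c(OC)cc(OC)c3c2Oc2c(OC)cc(Oc4cc(OC)cc(OC)c4)c(Br)c2O3)c1
A7 | alternative 3 | hepta-O-methyl ether of 20 | COc1cc(OC)cc(Oc2c(OC)cc(OC)c3c2Oc2c(OC)cc4oc5cc(OC)cc(OC)c5c4c2O3)c1
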